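(The numbers stand for no real mixture; the flask was simulated.)

Which flask, cold ochre or warm violet, ends with the larger excess of left-handed product, and how far does each excess fall below what the ratio of the rate constants gives?

- ochre: left-handed substrate 0.20 M; reagent 0.240 M; free catalyst 0.19 mM; impurity 29 µM; added ligand 0.95 mM; right-handed substrate 0.20 M; temperature 0 °C; time 3.0 h
- violet: left-handed substrate 0.20 M; reagent 0.240 M; free catalyst 0.19 mM; impurity 29 µM; added ligand 0.95 mM; right-handed substrate 0.20 M; temperature 25 °C; time 3.0 h

    reagent + free catalyst + left-handed substrate → free catalyst + left-handed product (k1 = 76000 /M²/h, Ea1 = 41.0 kJ/mol)
    reagent + free catalyst + right-handed substrate → free catalyst + right-handed product (k2 = 26300 /M²/h, Ea2 = 48.0 kJ/mol)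
    free catalyst + impurity → spent catalyst A (k3 = 6.31 × 10⁵ /M/h, Ea3 = 35.0 kJ/mol)
    2 free catalyst → spent catalyst B (k4 = 955 /M/h, Ea4 = 36.0 kJ/mol)
    free catalyst + added ligand ⇌ idle complex, settled at all times (K5 = 37700 /M, ΔH5 = −15.0 kJ/mol)
    (constants at 25 °C)

1. which flask leads in excess of left-handed product over right-handed product ("all alike" within 1.5 percentage points) (ochre / violet / all alike)
2. excess of left-handed product over right-handed product at the end, ochre
3. excess of left-handed product over right-handed product at the end, violet

- free catalyst is single-handed; left-handed substrate and right-handed substrate are mirror images of each other, charged as a racemate, each of them at the stated concentration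
- a doubled species enters its step squared and goes two at a time
- the list of constants is for 25 °C, to be carried to other temperatures by the activation energies and enthalpies
- an excess is the difference of the two amounts in percent of their sum
- an excess is below zero if the other one leads

**What do the two product-forming steps share?** Both carry reagent and free catalyst to the same power, so these cancel from the ratio of their rates. What remains is the two substrates and the two rate constants, and the rate constants give s, the selectivity factor: the left-handed rate constant over the right-handed one, 2.89 in violet.

**What does that do to the amounts?** Let θ be the left-handed rate constant times the time integral of reagent times free catalyst. The fraction of left-handed substrate left is then exp(−θ), and of right-handed substrate exp(−θ/s). So the left-handed fraction left equals the right-handed fraction raised to the power s. Before any depletion the excess is s minus one over s plus one, which is 48.6 % in violet.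

**And in the cold?** An Arrhenius factor scales in its exponent with the energy, so the left-handed step slows by 4.54 against 5.9 for the right-handed one. Ochre therefore has s = 3.74, and its excess starts at 57.8 %, higher than violet's.

**But the favoured substrate depletes. How far?** Take violet first. Impurity has an estimated lifetime of about 0.299 h against 3.0 h, so I count catalyst equal to the impurity charge as lost. The remaining catalyst, shared with the added ligand, leaves free catalyst at 5.24 µM. With reagent held at its charge, θ is 0.287. That conversion brings the mean reagent down to 0.206 M, so θ becomes 0.246. I then reckon that 21.8 % of the left-handed and 8.15 % of the right-handed substrate react, and my excess for violet is 45.5 %.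

**And ochre?** Here I keep the whole catalyst charge and hold reagent at its charge, which overstates both. In the cold the binding constant rises by 1.74, so I reckon free catalyst at 3.74 µM and θ at 0.0450. My excess for ochre is 57.3 %.

The forecast names ochre, with 57.4 % for ochre and 45.5 % for violet, on the ground that “Rates are first order in free catalyst, so only the unbound share matters.”

The simulation gives ochre in the lead, with 57.3 % for ochre and 45.5 % for violet.

In violet, 92 % of the right-handed substrate is left, and raised to the power 2.89 this gives 78.6 % for the left-handed substrate, where the reading is 78 %. The neighbouring flask repeats violet at 0 °C with amounts and time held, so its s is 3.74. Its right-handed substrate left, 99 %, gives 96.1 % for the left-handed substrate against a reading of 96 %. Those two fractions give an excess of 57.3 %, and that flask ends at 57.3 %.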